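**Retrosynthetic overview** (flavanone numbering O1, C2, C3, C4, C4a, C5–C8, C8a; ring A = its benzene ring, ring C = its pyranone ring)
1. Silyhermin B comes from its pentabenzyl ether by one global hydrogenolysis.
2. Ring C is closed and ring A attached in one aryne annulation of a β-silyloxy ester with 3,5-bis(benzyloxy)benzyne: the alkoxide makes O1–C8a, the resulting aryl anion makes C4–C4a. The enabling feature is that the neighbouring ring-A carbons C4a and C8a carry the C4 carbonyl and the ring oxygen O1 (an ortho-acyl aryl ether), while the C5 oxygen next to C4a polarises the aryne so that O1 goes to C8a.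
3. Because O1 sits on C2, β to the C4 carbonyl, the other partner is an acetate aldol; a catalytic asymmetric Mukaiyama aldol on the benzofuran aldehyde sets C2.
4. The trans-dihydrobenzofuran comes from an enantioselective rhodium-carbenoid C–H insertion of an aryl diazoacetate, then epimerisation, reduction, benzylation and formylation.
5. Ring order: dihydrofuran ring first (step 5), then ring C with ring A delivered whole as the aryne (step 12).

Key step: step 12

Remark: the sense of induction of Rh2(S-PTTL)4 (step 5) and of the (S)-configured binaphthyl Schiff-base ligand (step 9) is assumed by analogy with simpler substrates; the mirror-image catalyst would be used if a trial shows the opposite sense.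

**Step 1**
Reactants: 1 2-(benzyloxy)phenol
Product: 2 2-(benzyloxy)-4,6-dibromophenol
Conditions: NBS (2.05 equiv), iPr2NH (10 mol %), CH2Cl2, 0 °C to rt
Reagents that add atoms: N-bromosuccinimide, O=C1CCC(=O)N1Br
Why: Electrophilic aromatic bromination; the free hydroxyl is the stronger activator and should direct the two bromines to its free ortho and para positions.

**Step 2**
Reactants: 2 2-(benzyloxy)-4,6-dibromophenol; 3 [4-(benzyloxy)-3-methoxyphenyl]methanol
Product: 4 1-(benzyloxy)-2-{[4-(benzyloxy)-3-methoxyphenyl]methoxy}-3,5-dibromobenzene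
Conditions: PPh3, DIAD, THF, 0 °C to rt
Reagents that add atoms: none
Why: Mitsunobu etherification; the dibromophenol is acidic enough and the primary benzylic alcohol should react by clean SN2 displacement.

**Step 3**
Reactants: 4 1-(benzyloxy)-2-{[4-(benzyloxy)-3-methoxyphenyl]methoxy}-3,5-dibromobenzene
Product: 6 methyl {3-(benzyloxy)-2-{[4-(benzyloxy)-3-methoxyphenyl]methoxy}-5-bromophenyl}(oxo)acetate, via arylmagnesium chloride 5 (not isolated)
Conditions: iPrMgCl·LiCl (1.05 equiv), THF, −20 °C; then added to (CO2Me)2 (3 equiv), THF, −78 °C; dilute HCl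
Reagents that add atoms: dimethyl oxalate, COC(=O)C(=O)OC
Why: Halogen–magnesium exchange should occur at the bromine ortho to the alkoxy group (inductive activation and chelation, as known for 2,4-dibromoanisole), and inverse addition to excess oxalate should stop at the α-keto ester (Grignard acylation).

**Step 4**
Reactants: 6 methyl {3-(benzyloxy)-2-{[4-(benzyloxy)-3-methoxyphenyl]methoxy}-5-bromophenyl}(oxo)acetate
Product: 8 methyl {3-(benzyloxy)-2-{[4-(benzyloxy)-3-methoxyphenyl]methoxy}-5-bromophenyl}(diazo)acetate, via tosylhydrazone 7 (not isolated)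
Conditions: TsNHNH2 (1.1 equiv), toluene, 80 °C; then DBU (1.5 equiv), CH2Cl2, rt
Reagents that add atoms: p-toluenesulfonyl hydrazide, Cc1ccc(cc1)S(=O)(=O)NN
Why: Bamford–Stevens reaction; the tosylhydrazone of an aryl α-keto ester should lose sulfinate under mild base to give the donor/acceptor diazo ester.

**Step 5**
Reactants: 8 methyl {3-(benzyloxy)-2-{[4-(benzyloxy)-3-methoxyphenyl]methoxy}-5-bromophenyl}(diazo)acetate
Product: 9 methyl (2R,3S)-7-(benzyloxy)-2-[4-(benzyloxy)-3-methoxyphenyl]-5-bromo-2,3-dihydro-1-benzofuran-3-carboxylate (cis)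
Conditions: Rh2(S-PTTL)4 (dirhodium tetrakis[N-phthaloyl-(S)-tert-leucinate], 1 mol %), toluene, −60 °C
Reagents that add atoms: none
Why: Intramolecular 1,5 C–H insertion of a divalent-rhodium carbenoid into the ether-activated benzylic C–H bond, a reaction type established for 2-(benzyloxy)phenyl diazoacetates; the chiral carboxylate ligands should set C2 as R, and the concerted insertion should give the cis ester, whose C3 is corrected in step 6.

**Step 6**
Reactants: 9 methyl (2R,3S)-7-(benzyloxy)-2-[4-(benzyloxy)-3-methoxyphenyl]-5-bromo-2,3-dihydro-1-benzofuran-3-carboxylate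
Product: 11 [(2R,3S)-7-(benzyloxy)-2-[4-(benzyloxy)-3-methoxyphenyl]-5-bromo-2,3-dihydro-1-benzofuran-3-yl]methanol (trans), via trans ester 10 (not isolated)
Conditions: NaOMe (0.3 equiv), MeOH/THF, rt; then LiBH4 (3 equiv), 0 °C to rt
Reagents that add atoms: none
Why: Base epimerisation at the ester α-carbon should give the thermodynamically preferred trans ester (C3 set relative to the fixed C2), and ester reduction with LiBH4 should leave the aryl bromide untouched.

**Step 7**
Reactants: 11 [(2R,3S)-7-(benzyloxy)-2-[4-(benzyloxy)-3-methoxyphenyl]-5-bromo-2,3-dihydro-1-benzofuran-3-yl]methanol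
Product: 12 (2R,3S)-7-(benzyloxy)-2-[4-(benzyloxy)-3-methoxyphenyl]-3-[(benzyloxy)methyl]-5-bromo-2,3-dihydro-1-benzofuran
Conditions: NaH, BnBr, Bu4NI (cat.), THF/DMF, 0 °C to rt
Reagents that add atoms: benzyl bromide, BrCc1ccccc1
Why: Williamson ether synthesis; the benzyl ether keeps the primary hydroxyl from adding to the aryne and falls off with the other benzyl groups in the last step.

**Step 8**
Reactants: 12 (2R,3S)-7-(benzyloxy)-2-[4-(benzyloxy)-3-methoxyphenyl]-3-[(benzyloxy)methyl]-5-bromo-2,3-dihydro-1-benzofuran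
Product: 14 (2R,3S)-7-(benzyloxy)-2-[4-(benzyloxy)-3-methoxyphenyl]-3-[(benzyloxy)methyl]-2,3-dihydro-1-benzofuran-5-carbaldehyde, via aryllithium 13 (not isolated)
Conditions: n-BuLi (1.1 equiv), THF, −78 °C; then DMF (3 equiv), −78 to 0 °C; H2O
Reagents that add atoms: N,N-dimethylformamide, CN(C)C=O
Why: Bromine–lithium exchange followed by Bouveault formylation; exchange at −78 °C should be much faster than any deprotonation of the benzylic ether positions.

**Step 9**
Reactants: 14 (2R,3S)-7-(benzyloxy)-2-[4-(benzyloxy)-3-methoxyphenyl]-3-[(benzyloxy)methyl]-2,3-dihydro-1-benzofuran-5-carbaldehyde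
Product: 15 methyl (3S)-3-{(2R,3S)-7-(benzyloxy)-2-[4-(benzyloxy)-3-methoxyphenyl]-3-[(benzyloxy)methyl]-2,3-dihydro-1-benzofuran-5-yl}-3-[(trimethylsilyl)oxy]propanoate
Conditions: 1-methoxy-1-(trimethylsilyloxy)ethene (1.5 equiv); catalyst (5 mol %) from Ti(OiPr)4, (S)-2-[(3-bromo-5-tert-butyl-2-hydroxybenzylidene)amino]-2'-hydroxy-1,1'-binaphthyl and 3,5-di-tert-butylsalicylic acid; Et2O, −10 to 0 °C; filtration through Et3N-deactivated silica
Reagents that add atoms: 1-methoxy-1-(trimethylsilyloxy)ethene, COC(=C)O[Si](C)(C)C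
Why: Catalytic asymmetric Mukaiyama acetate aldol; the chiral tetravalent-titanium complex should select the aldehyde face and set the carbinol carbon as S (the remote ring stereocenters should not interfere), and silyl transfer should deliver the trimethylsilyl ether directly.

**Step 10**
Reactants: 16 3,5-bis(benzyloxy)phenol
Product: 17 3,5-bis(benzyloxy)-2-bromophenol
Conditions: NBS (1.0 equiv), iPr2NH (10 mol %), CH2Cl2, −78 °C
Reagents that add atoms: N-bromosuccinimide, O=C1CCC(=O)N1Br
Why: Amine-mediated ortho-selective bromination of a phenol; any 4-bromo isomer should be removable by chromatography.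

**Step 11**
Reactants: 17 3,5-bis(benzyloxy)-2-bromophenol
Product: 20 3,5-bis(benzyloxy)-2-(trimethylsilyl)phenyl trifluoromethanesulfonate, via silyl ether 18 (not isolated), via lithium phenoxide 19 (not isolated)
Conditions: HMDS, THF, 70 °C, then evaporation; n-BuLi (1.1 equiv), THF, −100 to −80 °C; Tf2O (1.2 equiv), −100 to −80 °C
Reagents that add atoms: hexamethyldisilazane, C[Si](C)(C)N[Si](C)(C)C; trifluoromethanesulfonic anhydride, O=S(=O)(OS(=O)(=O)C(F)(F)F)C(F)(F)F
Why: O-silylation, bromine–lithium exchange with retro-Brook migration of silicon from oxygen to carbon, and triflation of the phenoxide; this is the standard entry to ortho-silylaryl triflate aryne precursors.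

**Step 12**
Reactants: 15 methyl (3S)-3-{(2R,3S)-7-(benzyloxy)-2-[4-(benzyloxy)-3-methoxyphenyl]-3-[(benzyloxy)methyl]-2,3-dihydro-1-benzofuran-5-yl}-3-[(trimethylsilyl)oxy]propanoate; 20 3,5-bis(benzyloxy)-2-(trimethylsilyl)phenyl trifluoromethanesulfonate
Product: 24 (2S)-5,7-bis(benzyloxy)-2-{(2R,3S)-7-(benzyloxy)-2-[4-(benzyloxy)-3-methoxyphenyl]-3-[(benzyloxy)methyl]-2,3-dihydro-1-benzofuran-5-yl}-2,3-dihydro-4H-chromen-4-one, via aryne 21 (not isolated), via cesium alkoxide 22 (not isolated), via aryl anion 23 (not isolated)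
Conditions: 15 (1 equiv) and 20 (2 equiv) in THF, CsF (4.5 equiv), 18-crown-6 (2 equiv), 0 °C to rt; then AcOH, 0 °C
Reagents that add atoms: none
Why: Proposed new method: fluoride converts the ortho-silylaryl triflate 20 into 3,5-bis(benzyloxy)benzyne 21 and, in the same aprotic medium, frees the secondary alkoxide 22 from its trimethylsilyl ether; 22 adds to the aryne carbon remote from the flanking benzyloxy group (O1–C8a), and the aryl anion 23, now ortho to the new ether, attacks the methyl ester and expels methoxide (C4–C4a). The closest known reaction types are the fluoride-mediated annulation of arynes with salicylate esters to xanthones and the C–O insertion of arynes into carboxylic acids that leads to ortho-hydroxyaryl ketones and chromanones, but an aliphatic β-silyloxy ester has not been shown as the partner. Ring C closes by 6-exo-trig attack of the aryl anion on the ester carbonyl after the intermolecular O-arylation, and ring A arrives intact as the aryne. No new stereocenter is formed, because C2 was set in step 9 and only its O–Si bond is exchanged for O–aryl, so its configuration should be retained. The step needs regioselectivity on the unsymmetrical aryne, which the inductive effect of the benzyloxy group next to the triple bond should secure by directing the nucleophile to the distal carbon and leaving the carbanion beside it, the same sense as in known acyl-alkylations of 3-alkoxyarynes. It also needs acyl transfer to outrun protonation of the aryl anion, which the silyl mask (no O–H) and THF should secure, while the excess of 20 consumes the released methoxide and the cold acetic acid quench limits base-induced opening of the new flavanone ring.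

**Step 13**
Reactants: 24 (2S)-5,7-bis(benzyloxy)-2-{(2R,3S)-7-(benzyloxy)-2-[4-(benzyloxy)-3-methoxyphenyl]-3-[(benzyloxy)methyl]-2,3-dihydro-1-benzofuran-5-yl}-2,3-dihydro-4H-chromen-4-one
Product: 25 silyhermin B, (2S)-5,7-dihydroxy-2-[(2R,3S)-7-hydroxy-2-(4-hydroxy-3-methoxyphenyl)-3-(hydroxymethyl)-2,3-dihydro-1-benzofuran-5-yl]-2,3-dihydro-4H-chromen-4-one
Conditions: H2 (1 atm), Pd(OH)2/C, THF/MeOH, rt
Reagents that add atoms: none
Why: Catalytic hydrogenolysis of four aryl benzyl ethers and one alkyl benzyl ether; the exocyclic O–CH2Ph bonds should cleave faster than the two ring benzylic C–O bonds, and no stereocenter is touched.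

**Compound list**
1 | 2-(benzyloxy)phenol | Oc1ccccc1OCc1ccccc1 | starting material
2 | 2-(benzyloxy)-4,6-dibromophenol | Oc1c(Br)cc(Br)cc1OCc1ccccc1 | intermediate
3 | [4-(benzyloxy)-3-methoxyphenyl]methanol | COc1cc(CO)ccc1OCc1ccccc1 | starting material
4 | 1-(benzyloxy)-2-{[4-(benzyloxy)-3-methoxyphenyl]methoxy}-3,5-dibromobenzene | COc1cc(COc2c(Br)cc(Br)cc2OCc2ccccc2)ccc1OCc1ccccc1 | intermediate
5 | {3-(benzyloxy)-2-{[4-(benzyloxy)-3-methoxyphenyl]methoxy}-5-bromophenyl}magnesium chloride | COc1cc(COc2c([Mg]Cl)cc(Br)cc2OCc2ccccc2)ccc1OCc1ccccc1 | intermediate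
6 | methyl {3-(benzyloxy)-2-{[4-(benzyloxy)-3-methoxyphenyl]methoxy}-5-bromophenyl}(oxo)acetate | COC(=O)C(=O)c1cc(Br)cc(OCc2ccccc2)c1OCc1ccc(OCc2ccccc2)c(OC)c1 | intermediate
7 | N-tosylhydrazone of keto ester 6 | COC(=O)C(=NNS(=O)(=O)c1ccc(C)cc1)c1cc(Br)cc(OCc2ccccc2)c1OCc1ccc(OCc2ccccc2)c(OC)c1 | intermediate
8 | methyl {3-(benzyloxy)-2-{[4-(benzyloxy)-3-methoxyphenyl]methoxy}-5-bromophenyl}(diazo)acetate | COC(=O)C(=[N+]=[N-])c1cc(Br)cc(OCc2ccccc2)c1OCc1ccc(OCc2ccccc2)c(OC)c1 | intermediate
9 | methyl (2R,3S)-7-(benzyloxy)-2-[4-(benzyloxy)-3-methoxyphenyl]-5-bromo-2,3-dihydro-1-benzofuran-3-carboxylate (cis) | COc1cc([C@@H]2Oc3c(OCc4ccccc4)cc(Br)cc3[C@@H]2C(=O)OC)ccc1OCc1ccccc1 | intermediate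
10 | methyl (2R,3R)-7-(benzyloxy)-2-[4-(benzyloxy)-3-methoxyphenyl]-5-bromo-2,3-dihydro-1-benzofuran-3-carboxylate (trans) | COc1cc([C@@H]2Oc3c(OCc4ccccc4)cc(Br)cc3[C@H]2C(=O)OC)ccc1OCc1ccccc1 | intermediate
11 | [(2R,3S)-7-(benzyloxy)-2-[4-(benzyloxy)-3-methoxyphenyl]-5-bromo-2,3-dihydro-1-benzofuran-3-yl]methanol (trans) | COc1cc([C@@H]2Oc3c(OCc4ccccc4)cc(Br)cc3[C@H]2CO)ccc1OCc1ccccc1 | intermediate
12 | (2R,3S)-7-(benzyloxy)-2-[4-(benzyloxy)-3-methoxyphenyl]-3-[(benzyloxy)methyl]-5-bromo-2,3-dihydro-1-benzofuran | COc1cc([C@@H]2Oc3c(OCc4ccccc4)cc(Br)cc3[C@H]2COCc2ccccc2)ccc1OCc1ccccc1 | intermediate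
13 | 5-lithio derivative of 12 | COc1cc([C@@H]2Oc3c(OCc4ccccc4)cc([Li])cc3[C@H]2COCc2ccccc2)ccc1OCc1ccccc1 | intermediate
14 | (2R,3S)-7-(benzyloxy)-2-[4-(benzyloxy)-3-methoxyphenyl]-3-[(benzyloxy)methyl]-2,3-dihydro-1-benzofuran-5-carbaldehyde | COc1cc([C@@H]2Oc3c(OCc4ccccc4)cc(C=O)cc3[C@H]2COCc2ccccc2)ccc1OCc1ccccc1 | intermediate
15 | methyl (3S)-3-{(2R,3S)-7-(benzyloxy)-2-[4-(benzyloxy)-3-methoxyphenyl]-3-[(benzyloxy)methyl]-2,3-dihydro-1-benzofuran-5-yl}-3-[(trimethylsilyl)oxy]propanoate | COc1cc([C@@H]2Oc3c(OCc4ccccc4)cc([C@@H](O[Si](C)(C)C)CC(=O)OC)cc3[C@H]2COCc2ccccc2)ccc1OCc1ccccc1 | intermediate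
16 | 3,5-bis(benzyloxy)phenol | Oc1cc(OCc2ccccc2)cc(OCc2ccccc2)c1 | starting material
17 | 3,5-bis(benzyloxy)-2-bromophenol | Oc1cc(OCc2ccccc2)cc(OCc2ccccc2)c1Br | intermediate
18 | [3,5-bis(benzyloxy)-2-bromophenoxy]trimethylsilane | C[Si](C)(C)Oc1cc(OCc2ccccc2)cc(OCc2ccccc2)c1Br | intermediate
19 | lithium 3,5-bis(benzyloxy)-2-(trimethylsilyl)phenoxide | [Li]Oc1cc(OCc2ccccc2)cc(OCc2ccccc2)c1[Si](C)(C)C | intermediate
20 | 3,5-bis(benzyloxy)-2-(trimethylsilyl)phenyl trifluoromethanesulfonate | C[Si](C)(C)c1c(OS(=O)(=O)C(F)(F)F)cc(OCc2ccccc2)cc1OCc1ccccc1 | intermediate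
21 | 3,5-bis(benzyloxy)benzyne | C1#CC(OCc2ccccc2)=CC(OCc2ccccc2)=C1 | intermediate
22 | cesium alkoxide of 15 (silyl group removed) | COc1cc([C@@H]2Oc3c(OCc4ccccc4)cc([C@@H](O[Cs])CC(=O)OC)cc3[C@H]2COCc2ccccc2)ccc1OCc1ccccc1 | intermediate
23 | O-arylated ester with cesium on the aryl carbon between the ether and the benzyloxy group | COc1cc([C@@H]2Oc3c(OCc4ccccc4)cc([C@@H](Oc4cc(OCc5ccccc5)cc(OCc5ccccc5)c4[Cs])CC(=O)OC)cc3[C@H]2COCc2ccccc2)ccc1OCc1ccccc1 | intermediate
24 | (2S)-5,7-bis(benzyloxy)-2-{(2R,3S)-7-(benzyloxy)-2-[4-(benzyloxy)-3-methoxyphenyl]-3-[(benzyloxy)methyl]-2,3-dihydro-1-benzofuran-5-yl}-2,3-dihydro-4H-chromen-4-one | COc1cc([C@@H]2Oc3c(OCc4ccccc4)cc([C@@H]4CC(=O)c5c(OCc6ccccc6)cc(OCc6ccccc6)cc5O4)cc3[C@H]2COCc2ccccc2)ccc1OCc1ccccc1 | intermediate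
25 | silyhermin B | COc1cc([C@@H]2Oc3c(O)cc([C@@H]4CC(=O)c5c(O)cc(O)cc5O4)cc3[C@H]2CO)ccc1O | target

**Totals**
Total step count: 13. Longest linear sequence: 11 steps (steps 1–9, 12 and 13); steps 10 and 11 make the aryne precursor on a side branch.

**Steps most likely to fail**

1. Step 12 (proposed new method). The aryl anion may be protonated, or may deprotonate the ester α-position, before acyl transfer. The freed alkoxide may fragment by retro-aldol. Base-induced opening and reclosure of the flavanone ring may erode the C2 configuration. The fallback uses known chemistry and sets out from bromide 12. Bromine–lithium exchange (n-BuLi, THF, −78 °C), B(OiPr)3 and aqueous NH4Cl should give [(2R,3S)-7-(benzyloxy)-2-[4-(benzyloxy)-3-methoxyphenyl]-3-[(benzyloxy)methyl]-2,3-dihydro-1-benzofuran-5-yl]boronic acid F1. Commercial 5,7-dihydroxy-4H-chromen-4-one is benzylated (BnBr, K2CO3, DMF, 80 °C) to 5,7-bis(benzyloxy)-4H-chromen-4-one F2. A Hayashi–Miyaura asymmetric 1,4-addition of F1 to F2 ([Rh(OH)(cod)]2, electron-poor chiral biaryl bisphosphine MeO-F12-BIPHEP in the enantiomer that gives 2S, toluene/H2O, 50 °C), a reaction type established for 5,7-dioxygenated chromones, should give 24 directly, where the route is rejoined.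

2. Step 5. Enantiofacial discrimination by the chiral carboxylate ligands may be insufficient on this electron-rich, heavily substituted substrate, or the cis and trans insertion products may form with opposite sense at C2, which would erode purity on epimerisation. The fallback sets out from diazo ester 8 and replaces catalyst control by resolution through covalent diastereomers. Achiral Rh2(OAc)4 (CH2Cl2, rt) should give the racemic cis ester, that is 9 together with its enantiomer methyl (2S,3R)-7-(benzyloxy)-2-[4-(benzyloxy)-3-methoxyphenyl]-5-bromo-2,3-dihydro-1-benzofuran-3-carboxylate F3. NaOMe and then LiBH4 as in step 6 should lead through 10 and its enantiomer, the (2S,3S)-trans ester F4, to 11 together with its enantiomer, the (2S,3R)-alcohol F5. Esterification with (S)-2-methoxy-2-phenylacetic acid (DCC, DMAP, CH2Cl2) should give the (S)-O-methylmandelate of 11 F6 and the (S)-O-methylmandelate of the enantiomeric alcohol F7, to be separated by chromatography or crystallisation. K2CO3/MeOH on F6 should return 11, where the route is rejoined.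

3. Step 9. Facial selectivity or turnover of the titanium catalyst may be poor with this electron-rich aryl aldehyde, and the silyl ether may be lost on isolation. The fallback sets out from aldehyde 14. Roskamp homologation (methyl diazoacetate, SnCl2 cat., CH2Cl2, rt) should give methyl 3-{(2R,3S)-7-(benzyloxy)-2-[4-(benzyloxy)-3-methoxyphenyl]-3-[(benzyloxy)methyl]-2,3-dihydro-1-benzofuran-5-yl}-3-oxopropanoate F8. Noyori–Ikariya asymmetric transfer hydrogenation (RuCl(p-cymene)[(S,S)-TsDPEN], HCO2H/Et3N, rt) should give the (3S)-3-hydroxypropanoate F9, the sense following that of acetophenone reduction. TMSCl and imidazole (CH2Cl2, 0 °C) should then give 15, where the route is rejoined.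

**Further compounds**
F1 | step 12 | [(2R,3S)-7-(benzyloxy)-2-[4-(benzyloxy)-3-methoxyphenyl]-3-[(benzyloxy)methyl]-2,3-dihydro-1-benzofuran-5-yl]boronic acid | COc1cc([C@@H]2Oc3c(OCc4ccccc4)cc(B(O)O)cc3[C@H]2COCc2ccccc2)ccc1OCc1ccccc1
F2 | step 12 | 5,7-bis(benzyloxy)-4H-chromen-4-one | O=c1ccoc2cc(OCc3ccccc3)cc(OCc3ccccc3)c12
F3 | step 5 | methyl (2S,3R)-7-(benzyloxy)-2-[4-(benzyloxy)-3-methoxyphenyl]-5-bromo-2,3-dihydro-1-benzofuran-3-carboxylate (enantiomer of 9) | COc1cc([C@H]2Oc3c(OCc4ccccc4)cc(Br)cc3[C@H]2C(=O)OC)ccc1OCc1ccccc1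
F4 | step 5 | methyl (2S,3S)-7-(benzyloxy)-2-[4-(benzyloxy)-3-methoxyphenyl]-5-bromo-2,3-dihydro-1-benzofuran-3-carboxylate (enantiomer of 10) | COc1cc([C@H]2Oc3c(OCc4ccccc4)cc(Br)cc3[C@@H]2C(=O)OC)ccc1OCc1ccccc1
F5 | step 5 | [(2S,3R)-7-(benzyloxy)-2-[4-(benzyloxy)-3-methoxyphenyl]-5-bromo-2,3-dihydro-1-benzofuran-3-yl]methanol (enantiomer of 11) | COc1cc([C@H]2Oc3c(OCc4ccccc4)cc(Br)cc3[C@@H]2CO)ccc1OCc1ccccc1
F6 | step 5 | [(2R,3S)-7-(benzyloxy)-2-[4-(benzyloxy)-3-methoxyphenyl]-5-bromo-2,3-dihydro-1-benzofuran-3-yl]methyl (2S)-2-methoxy-2-phenylacetate | COc1cc([C@@H]2Oc3c(OCc4ccccc4)cc(Br)cc3[C@H]2COC(=O)[C@@H](OC)c2ccccc2)ccc1OCc1ccccc1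
F7 | step 5 | [(2S,3R)-7-(benzyloxy)-2-[4-(benzyloxy)-3-methoxyphenyl]-5-bromo-2,3-dihydro-1-benzofuran-3-yl]methyl (2S)-2-methoxy-2-phenylacetate | COc1cc([C@H]2Oc3c(OCc4ccccc4)cc(Br)cc3[C@@H]2COC(=O)[C@@H](OC)c2ccccc2)ccc1OCc1ccccc1
F8 | step 9 | methyl 3-{(2R,3S)-7-(benzyloxy)-2-[4-(benzyloxy)-3-methoxyphenyl]-3-[(benzyloxy)methyl]-2,3-dihydro-1-benzofuran-5-yl}-3-oxopropanoate | COc1cc([C@@H]2Oc3c(OCc4ccccc4)cc(C(=O)CC(=O)OC)cc3[C@H]2COCc2ccccc2)ccc1OCc1ccccc1
F9 | step 9 | methyl (3S)-3-{(2R,3S)-7-(benzyloxy)-2-[4-(benzyloxy)-3-methoxyphenyl]-3-[(benzyloxy)methyl]-2,3-dihydro-1-benzofuran-5-yl}-3-hydroxypropanoate | COc1cc([C@@H]2Oc3c(OCc4ccccc4)cc([C@@H](O)CC(=O)OC)cc3[C@H]2COCc2ccccc2)ccc1OCc1ccccc1
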